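**Retrosynthetic overview**
1. Feature (rings lettered A–E from the 2,4,6-trihydroxyphenoxy end): in ring C, C4–OH lies between oxygenated C3 (OH) and C5 (O–ring D) and para to C1 (O–ring B), and C2 and C6 are the only C–H positions. C3–C4–C5 is therefore a masked 1,3-dioxygenated acetone and C2–C1–C6 a masked 2-aryloxymalonaldehyde.
2. Disconnections: first the twelve O–CH3 bonds (last step), then C2–C3 and C5–C6 of ring C. This splits the pentamer into a D–E aryloxy(methoxy)acetone and an A–B 2-aryloxy-3-(dimethylamino)acrolein.
3. Both aryl–O bonds of ring C are made beforehand as phenol O-alkylations at sp3 carbon (bromoacetal for A–B, glycidyl methyl ether for D–E).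
4. Each 2-aryloxyphenol half comes from a trimethoxyphenol and an ortho-bromobenzaldehyde by Ullmann coupling, then Baeyer–Villiger exchange of CHO for OH.
5. Ring order: A, B, D and E are bought as arenes. Ring C is the only ring built, and it is closed in the penultimate step.

Key step: step 10

Assumption: the two ortho-bromobenzaldehydes used as ring B and ring D electrophiles are taken as catalogue compounds; the target holds no stereocentre, so no stereocontrol is needed.

**Route**

Step 1
Reactants: 1 2,4,6-trimethoxyphenol; 2 2-bromo-4,6-dimethoxybenzaldehyde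
Product: 3 2,4-dimethoxy-6-(2,4,6-trimethoxyphenoxy)benzaldehyde
Conditions: CuI (cat.), picolinic acid (cat.), K3PO4, DMSO, 90 °C, Ar
Reagents that add atoms: none
Why: Ligand-accelerated Ullmann diaryl ether synthesis; the bromide is ortho to the formyl group, which speeds copper-mediated substitution, the picolinic acid system is suited to ortho,ortho'-disubstituted phenols, and argon protects the oxidation-prone phenoxide.

Step 2
Reactants: 3 2,4-dimethoxy-6-(2,4,6-trimethoxyphenoxy)benzaldehyde
Product: 5 2,4-dimethoxy-6-(2,4,6-trimethoxyphenoxy)phenol (A–B phenol), via aryl formate 4 (not isolated)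
Conditions: mCPBA, CH2Cl2, 0 °C to rt, aq. NaHCO3 wash; then K2CO3 (cat.), MeOH, rt
Reagents that add atoms: mCPBA (3-chloroperoxybenzoic acid), OOC(=O)c1cccc(Cl)c1
Why: Baeyer–Villiger oxidation of an electron-rich benzaldehyde (Dakin-type outcome); the trioxygenated aryl group migrates in preference to hydride, and base-catalysed methanolysis then cleaves the crude formate.

Step 3
Reactants: 5 A–B phenol; 6 bromoacetaldehyde diethyl acetal
Product: 7 2-(2,2-diethoxyethoxy)-1,5-dimethoxy-3-(2,4,6-trimethoxyphenoxy)benzene
Conditions: K2CO3, DMF, 120 °C, Ar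
Reagents that add atoms: none
Why: Williamson ether synthesis; the phenoxide displaces the primary bromide by SN2, with heat making up for the sluggish β,β-dialkoxy electrophile and the flanked phenol.

Step 4
Reactants: 7 aryloxyacetaldehyde diethyl acetal
Product: 8 2-[2,4-dimethoxy-6-(2,4,6-trimethoxyphenoxy)phenoxy]acetaldehyde
Conditions: 1 M aq. HCl, THF, 50 °C; used crude
Reagents that add atoms: water, O
Why: Acid-catalysed acetal hydrolysis; both ring B positions ortho to the ether oxygen are blocked, so benzofuran-type cyclodehydration cannot occur, and dilute acid spares the nucleophilic ring A from Friedel–Crafts hydroxyalkylation.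

Step 5
Reactants: 8 aryloxyacetaldehyde
Product: 9 (Z)-3-(dimethylamino)-2-[2,4-dimethoxy-6-(2,4,6-trimethoxyphenoxy)phenoxy]prop-2-enal
Conditions: HC(OMe)2NMe2 (excess), toluene, 90 °C
Reagents that add atoms: N,N-dimethylformamide dimethyl acetal, COC(OC)N(C)C
Why: Aminomethylenation of an activated methylene with an amide acetal; the reagent does not attack the electron-rich arenes (a Vilsmeier reagent would formylate ring A), and the push–pull enal should settle in the Z form with NMe2 trans to CHO.

Step 6
Reactants: 10 3,4,5-trimethoxyphenol; 11 2-bromo-3,4,5-trimethoxybenzaldehyde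
Product: 12 3,4,5-trimethoxy-2-(3,4,5-trimethoxyphenoxy)benzaldehyde
Conditions: CuI (cat.), picolinic acid (cat.), K3PO4, DMSO, 100 °C, Ar
Reagents that add atoms: none
Why: Ullmann diaryl ether synthesis; the phenol is unhindered and the ortho-formyl group activates the flanked C–Br bond, as in couplings of 2-bromo-3,4,5-trimethoxybenzoyl derivatives with phenols.

Step 7
Reactants: 12 3,4,5-trimethoxy-2-(3,4,5-trimethoxyphenoxy)benzaldehyde
Product: 14 3,4,5-trimethoxy-2-(3,4,5-trimethoxyphenoxy)phenol (D–E phenol), via aryl formate 13 (not isolated)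
Conditions: mCPBA, CH2Cl2, 0 °C to rt, aq. NaHCO3 wash; then K2CO3 (cat.), MeOH, rt
Reagents that add atoms: mCPBA (3-chloroperoxybenzoic acid), OOC(=O)c1cccc(Cl)c1
Why: Baeyer–Villiger oxidation followed by formate methanolysis; the para-methoxy and ortho-aryloxy donors give the aryl group the higher migratory aptitude.

Step 8
Reactants: 14 D–E phenol; 15 racemic glycidyl methyl ether
Product: 16 racemic 1-methoxy-3-[3,4,5-trimethoxy-2-(3,4,5-trimethoxyphenoxy)phenoxy]propan-2-ol
Conditions: K2CO3 (cat.), DMF, 90 °C
Reagents that add atoms: none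
Why: Base-catalysed SN2 opening of the epoxide by phenoxide at the unsubstituted terminal carbon; the carbinol centre is carried over unchanged from the racemic epoxide and is removed in step 9.

Step 9
Reactants: 16 racemic secondary alcohol
Product: 17 1-methoxy-3-[3,4,5-trimethoxy-2-(3,4,5-trimethoxyphenoxy)phenoxy]propan-2-one
Conditions: Dess–Martin periodinane, CH2Cl2, rt
Reagents that add atoms: none
Why: Dess–Martin oxidation of a secondary alcohol under near-neutral conditions, which leaves the electron-rich arenes and the base-sensitive α-aryloxy ketone untouched.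

Step 10
Reactants: 9 A–B aminoacrolein; 17 D–E ketone
Product: 19 pentamer dodecamethyl ether with free ring C C4–OH, via open-chain keto enal 18 (not isolated)
Conditions: t-BuOK (2.5 equiv), THF, 0 °C to 65 °C (17 added slowly to 9 and base); then AcOH
Reagents that add atoms: none
Why: t-BuOK generates the enolate of 17 (the aryloxy-bearing α-carbon is the more acidic), which adds to the NMe2-bearing carbon of the push–pull enal 9 and expels dimethylamine in a vinylogous addition–elimination, forming C5–C6 and giving keto enal 18 as a delocalised anion whose double-bond geometry is mobile. Once the formyl group has swung cis to the ketone arm, the methoxy-bearing α'-carbon attacks it in a 6-(enolendo)-exo-trig aldol closure that forms C2–C3 and ring C; loss of water and enolisation then give the phenoxide, whose aromatic stabilisation makes the sequence irreversible. The closest known reaction type is the [3+3] phenol synthesis from ketones with two α-methylene groups and malonaldehyde equivalents (sodium nitromalonaldehyde, vinamidinium salts, 3-aminoacroleins), applied here to a ketone that carries an oxygen on each α-carbon. No stereocentre remains, since the sp3 centre of 18 is erased on aromatisation. Regiochemistry needs no control because C2 and C6 are equivalent termini of the three-carbon unit, so either order of bond formation and either pairing ends in the same arene. The selectivity needed is C- over O-attack and cross- over self-condensation, and it is secured by the non-enolisable enal 9, by slow addition of 17 to 9 and base, and by the reversibility of every step before aromatisation.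

Step 11
Reactants: 19 pentamer dodecamethyl ether
Product: 20 pseudopentafuhalol D
Conditions: BBr3 (excess), CH2Cl2, −78 °C to rt, Ar; then ice-water; degassed solvents, Sephadex LH-20
Reagents that add atoms: none
Why: BBr3-mediated aryl methyl ether cleavage; each ether oxygen binds boron and bromide attacks the methyl carbon by SN2, whereas the four diaryl ether bonds offer no sp3 carbon and stay intact, and hydrolysis then frees all thirteen hydroxyl groups.

**Compound list**
1 | 2,4,6-trimethoxyphenol (ring A) | COc1cc(OC)c(O)c(OC)c1 | starting material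
2 | 2-bromo-4,6-dimethoxybenzaldehyde (ring B) | COc1cc(Br)c(C=O)c(OC)c1 | starting material
3 | 2,4-dimethoxy-6-(2,4,6-trimethoxyphenoxy)benzaldehyde | COc1cc(OC)c(C=O)c(Oc2c(OC)cc(OC)cc2OC)c1 | intermediate
4 | 2,4-dimethoxy-6-(2,4,6-trimethoxyphenoxy)phenyl formate (not isolated) | COc1cc(OC)c(OC=O)c(Oc2c(OC)cc(OC)cc2OC)c1 | intermediate
5 | 2,4-dimethoxy-6-(2,4,6-trimethoxyphenoxy)phenol (A–B phenol) | COc1cc(OC)c(O)c(Oc2c(OC)cc(OC)cc2OC)c1 | intermediate
6 | bromoacetaldehyde diethyl acetal | CCOC(CBr)OCC | starting material
7 | 2-(2,2-diethoxyethoxy)-1,5-dimethoxy-3-(2,4,6-trimethoxyphenoxy)benzene | CCOC(COc1c(OC)cc(OC)cc1Oc1c(OC)cc(OC)cc1OC)OCC | intermediate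
8 | 2-[2,4-dimethoxy-6-(2,4,6-trimethoxyphenoxy)phenoxy]acetaldehyde | O=CCOc1c(OC)cc(OC)cc1Oc1c(OC)cc(OC)cc1OC | intermediate
9 | (Z)-3-(dimethylamino)-2-[2,4-dimethoxy-6-(2,4,6-trimethoxyphenoxy)phenoxy]prop-2-enal | CN(C)/C=C(/C=O)Oc1c(OC)cc(OC)cc1Oc1c(OC)cc(OC)cc1OC | intermediate
10 | 3,4,5-trimethoxyphenol (ring E) | COc1cc(O)cc(OC)c1OC | starting material
11 | 2-bromo-3,4,5-trimethoxybenzaldehyde (ring D) | COc1cc(C=O)c(Br)c(OC)c1OC | starting material
12 | 3,4,5-trimethoxy-2-(3,4,5-trimethoxyphenoxy)benzaldehyde | COc1cc(C=O)c(Oc2cc(OC)c(OC)c(OC)c2)c(OC)c1OC | intermediate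
13 | 3,4,5-trimethoxy-2-(3,4,5-trimethoxyphenoxy)phenyl formate (not isolated) | COc1cc(OC=O)c(Oc2cc(OC)c(OC)c(OC)c2)c(OC)c1OC | intermediate
14 | 3,4,5-trimethoxy-2-(3,4,5-trimethoxyphenoxy)phenol (D–E phenol) | COc1cc(O)c(Oc2cc(OC)c(OC)c(OC)c2)c(OC)c1OC | intermediate
15 | racemic glycidyl methyl ether | COCC1CO1 | starting material
16 | racemic 1-methoxy-3-[3,4,5-trimethoxy-2-(3,4,5-trimethoxyphenoxy)phenoxy]propan-2-ol | COCC(O)COc1cc(OC)c(OC)c(OC)c1Oc1cc(OC)c(OC)c(OC)c1 | intermediate
17 | 1-methoxy-3-[3,4,5-trimethoxy-2-(3,4,5-trimethoxyphenoxy)phenoxy]propan-2-one | COCC(=O)COc1cc(OC)c(OC)c(OC)c1Oc1cc(OC)c(OC)c(OC)c1 | intermediate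
18 | (E)-2-(A–B aryloxy)-4-(D–E aryloxy)-6-methoxy-5-oxohex-2-enal, racemic at C4, drawn in the geometry that can close; present as its delocalised potassium salt (not isolated) | COCC(=O)C(Oc1cc(OC)c(OC)c(OC)c1Oc1cc(OC)c(OC)c(OC)c1)/C=C(/Oc1c(OC)cc(OC)cc1Oc1c(OC)cc(OC)cc1OC)C=O | intermediate
19 | pentamer with free ring C C4–OH and twelve methyl ethers | COc1cc(OC)c(Oc2cc(OC)cc(OC)c2Oc2cc(OC)c(O)c(Oc3cc(OC)c(OC)c(OC)c3Oc3cc(OC)c(OC)c(OC)c3)c2)c(OC)c1 | intermediate
20 | pseudopentafuhalol D | Oc1cc(O)c(Oc2cc(O)cc(O)c2Oc2cc(O)c(O)c(Oc3cc(O)c(O)c(O)c3Oc3cc(O)c(O)c(O)c3)c2)c(O)c1 | target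

**Totals**
Total step count: 11.
Longest linear sequence: 7 (steps 1–5, 10, 11). The D–E branch (steps 6–9) joins at step 10.

**Steps most likely to fail**

Step 10.
- Risk: self-aldol condensation of the ketone enolate may outrun attack on the weakly electrophilic vinylogous formamide. The enolate may also expel aryloxide. The sequence may stop after the first C–C bond if the delocalised anion stays in its extended geometry.
- Fallback: ring C is taken from a preformed arene and both of its aryl ether bonds are made by copper-catalysed coupling. The fallback sets out from phenol 5, uses phenol 14 as the second partner, and comes back to the route at target 20.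
- Commercial 2-bromo-6-methoxyphenol F1 is iodinated para to the hydroxyl (NIS, MeCN) to 2-bromo-4-iodo-6-methoxyphenol F2. O-Methylation (MeI, K2CO3, acetone) then gives 1-bromo-5-iodo-2,3-dimethoxybenzene F3.
- Phenol 5 is coupled at the unhindered and more reactive C–I bond (CuI, picolinic acid, K3PO4, DMSO, 80 °C) to give the A–B–C bromide F4.
- Phenol 14 is then coupled at the remaining C–Br bond (same catalyst system, 110 °C) to give the pentamer tridecamethyl ether F5. It differs from 19 only by a methyl group on the C4 oxygen, and BBr3 as in step 11 cleaves it to 20.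

Step 11.
- Risk: cleavage may stay incomplete when partly demethylated boron complexes precipitate. The pyrogallol- and hydroxyquinol-type rings may also oxidise in air during aqueous work-up and chromatography.
- Fallback: capture and release instead of direct isolation. It sets out from 19 and comes back at 20.
- The crude product of the BBr3 treatment is not purified but acetylated at once (Ac2O, pyridine, Ar) to the air-stable pseudopentafuhalol D tridecaacetate F6.
- F6 can be separated on silica from under-demethylated material. Acid-catalysed methanolysis under argon (AcCl cat., degassed MeOH, rt) then releases 20 with volatile by-products only.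

Step 1.
- Risk: substitution at copper may be slow because both partners are ortho-substituted. Hydrodebromination of the aldehyde and oxidation of the very electron-rich phenoxide may compete.
- Fallback: metal-free nucleophilic aromatic substitution. It sets out from phenol 1 and comes back at aldehyde 3.
- 1-Fluoro-3,5-dimethoxybenzene F7 is formylated under Vilsmeier–Haack conditions (POCl3, DMF) at the less hindered position para to one methoxy group. This gives 2-fluoro-4,6-dimethoxybenzaldehyde F8.
- The caesium phenoxide of 1 then displaces the ortho-formyl-activated fluoride (Cs2CO3, DMA, 140 °C, Ar) to give 3.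

**Further compounds**
F1 | step 10 | 2-bromo-6-methoxyphenol | COc1cccc(Br)c1O
F2 | step 10 | 2-bromo-4-iodo-6-methoxyphenol | COc1cc(I)cc(Br)c1O
F3 | step 10 | 1-bromo-5-iodo-2,3-dimethoxybenzene | COc1cc(I)cc(Br)c1OC
F4 | step 10 | A–B–C bromide, 1-bromo-2,3-dimethoxy-5-[2,4-dimethoxy-6-(2,4,6-trimethoxyphenoxy)phenoxy]benzene | COc1cc(Oc2c(OC)cc(OC)cc2Oc2c(OC)cc(OC)cc2OC)cc(Br)c1OC
F5 | step 10 | pentamer tridecamethyl ether | COc1cc(OC)c(Oc2cc(OC)cc(OC)c2Oc2cc(OC)c(OC)c(Oc3cc(OC)c(OC)c(OC)c3Oc3cc(OC)c(OC)c(OC)c3)c2)c(OC)c1
F6 | step 11 | pseudopentafuhalol D tridecaacetate | CC(=O)Oc1cc(OC(C)=O)c(Oc2cc(OC(C)=O)cc(OC(C)=O)c2Oc2cc(OC(C)=O)c(OC(C)=O)c(Oc3cc(OC(C)=O)c(OC(C)=O)c(OC(C)=O)c3Oc3cc(OC(C)=O)c(OC(C)=O)c(OC(C)=O)c3)c2)c(OC(C)=O)c1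
F7 | step 1 | 1-fluoro-3,5-dimethoxybenzene | COc1cc(F)cc(OC)c1
F8 | step 1 | 2-fluoro-4,6-dimethoxybenzaldehyde | COc1cc(F)c(C=O)c(OC)c1
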